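## Structural features

The target joins two units through a methylene carbon (C11): a 2-hydroxy-5-(3-methylbutylamino)-1,4-benzoquinone, attached at its C3, and a rearranged drimane decalin, attached at C9 (terpenoid numbering throughout: ring A = C1–C5 and C10, ring B = C5–C10). Ring A carries only the C4 gem-dimethyl group and has no stereocentre of its own. Ring B carries the trisubstituted C5=C6 alkene, a secondary methyl at C8, the all-carbon quaternary C9 (methyl and C11) and the ring-fusion methine C10. The three stereocentres C8, C9 and C10 are contiguous (8S,9R,10S): the C8 and C9 methyl groups are cis, and H10 is cis to C11 and trans to the C9 methyl. The hydroxy-aminoquinone is the fragile part (bases, nucleophiles and reductants all act on it) and is best carried as a 2,3,5,6-tetramethoxyphenyl group until the end; the C5=C6 alkene beside the quaternary C4 is the second sensitive site, because protonation there opens cationic 1,2-shift pathways. The real difficulty is the quaternary C9, flanked by two tertiary stereocentres and bearing a neopentyl-type benzylic carbon, together with the relative configuration at C10. The key step exploits two facts: ring A is stereochemically blank apart from C10, and a C4 gem-dimethyl group beside a C5=C6 alkene is what deconjugative dimethylation of a 4-en-3-one delivers. Ring A can therefore be annulated onto a ring B ketone (carbonyl at C5) by forming C1–C10 and C4–C5, and C10 stays epimerisable (α to the C5 carbonyl before closure, γ to the C3 carbonyl after) so that it can settle under thermodynamic control.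

## Logic of the disconnections

22 ⇒ 20 + 21. The bond cut is the quinone C5–N bond. A methoxy group at C5 of a 2-hydroxyquinone is a vinylogous ester that exchanges with primary amines, so the only nitrogen and the most polar functionality arrive last. The forward step must deliver the amine to C5 only, which requires the C2 oxygen to be a free hydroxyl before the amine is added.

20 ⇒ 19. The C2 hydroxyl is traced back to a methoxy group (O–CH3 bond restored). This makes the two quinone oxygens at C2 and C5 identical and derives both from one symmetrical arene. The forward step must exchange the methoxy group next to the alkyl substituent and leave the other.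

19 ⇒ 18. The two quinone carbonyls are traced back to aryl methyl ethers. The quinone is thereby masked as a robust tetra-ether that tolerates organometallics, strong base and hydrazine. The forward oxidation must spare the C5=C6 alkene.

18 ⇒ 16. A carbonyl is reinstated at C3. It is the handle that allows the C4 methyl groups to be introduced and places the alkene. The forward step must remove a neopentyl-type ketone without disturbing the alkene or the aryl ethers.

16 ⇒ 15. Both C4–CH3 bonds are cut and the alkene is returned to conjugation (C4=C5). The result is a plain octalone, the retron of a Robinson annulation. The forward step must alkylate twice at C4 through the extended dienolate formed by removing a C6 hydrogen.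

15 ⇒ 11 + 12. The C1–C10 and C4–C5 bonds are cut, which removes ring A and the C10 stereocentre. What remains is a monocyclic, regiodefined enol derivative of a C5 ketone, and a four-carbon acceptor. The forward step must form the first bond at C10 and not at C6, and must end with H10 cis to C11.

11 ⇒ 5 + 9. The C9–C11 bond is cut (and the O–Si bond with it). The quaternary centre reduces to the β-carbon of an enone, and the enol ether regiochemistry is explained by the conjugate addition itself. The forward step must add the benzylic carbon trans to the C8 methyl and trap the enolate before it can equilibrate.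

9 ⇒ 8 ⇒ 6. The C11–Cl bond and then the aryl–C11 bond are cut. The arene is reached in two operations from a symmetrical, commercial tetra-ether whose two free positions are equivalent. The forward steps require only clean monometalation.

5 ⇒ 4 ⇒ 3. The C9–CH3 bond is cut. The methyl group comes from a methyl nucleophile added to the enone and the unsaturation is restored from the trapped enol ether. The forward steps must keep the C8 stereocentre, which is γ to the carbonyl, away from base.

3 ⇒ 2 ⇒ 1. The enone C=C bond is traced to a silyl enol ether and this to a symmetrical ketone. All absolute stereochemistry is thereby reduced to one enantiotopic-proton selection. The forward step must distinguish the two α-methylene groups of 1 with a chiral base.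

## Other disconnections considered

Alternative 1: The cut is through C4–C5 and C9–C10 together, with three 1,2-shifts behind it. In the forward direction the farnesyl arene A1 would be protonated at its terminal alkene by a chiral tin-based Lewis-acid-assisted Brønsted acid (SnCl4 on a binaphthol monoether) and cyclise to the trans-fused drimenyl arene A2. Acid treatment of A2 would then protonate C7=C8 and relay H9 to C8, the C10 methyl to C9 and H5 to C10, ending by loss of H6 to give 18.
- In its favour: A1 is one alkylation away from aryllithium 7, both rings form in one step, and the suprafacial shifts translate the trans-decalin of A2 stereospecifically into the 8,9,10 pattern of the target. On step economy this plan is the better one, about seven steps against thirteen.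
- Against it here: the arene is a bystander and not the terminating nucleophile, so enantiofacial control of the initiating protonation has little to hold on to. The electron-rich ring competes for acid. The termination of the cyclisation has several alkene outcomes. The friedo cascade has several exits (stopping early, or going on by a C4 methyl shift to the 4,5-dimethyl series).
- Comparison: on structure this plan sets all three stereocentres from one catalyst-controlled event plus cationic relay, whereas the chosen plan sets them one at a time by substrate control. On mechanism the chosen plan places the alkene by enolate chemistry, where the regiochemistry is traceable, and the cationic route relies on kinetic partitioning of carbocations.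

Alternative 2: The cut is the C9–C10 bond, seen as the product of a [3,3] shift in which C6–O breaks. In the forward direction the δ-lactone A3 (4-methyl and 6-cyclohexenyl trans) would be converted into its silyl ketene acetal (KN(SiMe3)2, Me3SiCl), which on warming would contract to the carbocyclic acid A4.
- In its favour: the ring enforces a boat transition state, so the C6 carbinol configuration is relayed strictly to C9 and C10, and H10 ends cis to C11 by geometry. On stereochemical rigour at C9 and C10 this plan is the better one. On placement of the C5=C6 alkene it is the equal of the chosen plan.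
- Against it here: A3 needs its own stereocontrolled synthesis (two stereocentres in a 1,3-trans relationship, a hindered cyclohexenyl carbinol and an α-arylmethyl group). The rearrangement must forge a quaternary centre from a fully substituted ketene acetal next to a gem-dimethyl-bearing ring. The carboxyl group of A4 must then be taken down to a methyl group through neopentyl intermediates.
- Comparison: on step economy this plan is clearly the longer one. On mechanism it replaces a thermodynamic C10 assignment by a stereospecific pericyclic one.

Alternative 3: The cut is through C7–C8 and C9–C10. In the forward direction the diene A5 and the enal A6 would combine under a chiral oxazaborolidinium Lewis acid to the aldehyde A7. Aryllithium 7 would then add to the aldehyde carbon of A7 and the benzylic oxygen would be removed to reach 18.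
- In its favour: ring B and all three stereocentres would arise in one convergent step (the cis methyl pair from the E geometry of A6, H10 cis to C11 from exo addition). On convergence and step count this plan is the better one, about eight steps.
- Against it here: A6 is an α,β-disubstituted enal and a sluggish dienophile, and A5 is hindered at the diene by the neighbouring gem-dimethyl group. Regiochemistry, exo selectivity and facial selectivity must all be delivered at once by the catalyst, with no later chance to correct C10. The benzylic deoxygenation next to a quaternary carbon invites cationic rearrangement.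
- Comparison: on structure both plans build C9–C10 late, but the chosen plan forms it by an enolate addition whose stereochemical outcome can be equilibrated. On mechanism the chosen plan uses only substrate-controlled, individually checkable events and accepts a longer sequence for that.

Key step: step 8

Assumption: the (R,R)-configured lithium amide is taken to give the (S)-enol silane 2, by analogy with the behaviour of this base towards 4-tert-butylcyclohexanone; the (S,S)-amide would be used if the sense proved opposite.

## Route

Step 1
Reactants: 1 4-methylcyclohexan-1-one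
Product: 2 trimethyl{[(4S)-4-methylcyclohex-1-en-1-yl]oxy}silane
Conditions: lithium (R,R)-bis(1-phenylethyl)amide (from the amine and n-BuLi), Me3SiCl (internal quench), THF, −100 °C; Et3N, NaHCO3(aq)
Reagents that add atoms: chlorotrimethylsilane, C[Si](C)(C)Cl
Why: Asymmetric deprotonation of a prochiral 4-substituted cyclohexanone by a C2-symmetric chiral lithium amide; the base selects one of the two enantiotopic axial α-hydrogens, which makes C4 (the future C8) stereogenic, and the internal silyl quench prevents enolate equilibration.

Step 2
Reactants: 2 trimethyl{[(4S)-4-methylcyclohex-1-en-1-yl]oxy}silane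
Product: 3 (4S)-4-methylcyclohex-2-en-1-one
Conditions: Pd(OAc)2 (10 mol %), O2 (1 atm), DMSO, 25 °C
Reagents that add atoms: none
Why: Saegusa–Ito oxidation: divalent palladium forms the α-palladated ketone from the enol silane and β-hydride elimination gives the enone on the side fixed in step 1, while O2 reoxidises zerovalent palladium; the medium is neutral, so the γ-stereocentre is not epimerised.

Step 3
Reactants: 3 (4S)-4-methylcyclohex-2-en-1-one
Product: 4 trimethyl{[(3R,4S)-3,4-dimethylcyclohex-1-en-1-yl]oxy}silane
Conditions: Me2CuLi (from MeLi and CuI), Me3SiCl, THF, −78 °C; Et3N, NaHCO3(aq)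
Reagents that add atoms: lithium dimethylcuprate, [Li+].C[Cu-]C; chlorotrimethylsilane, C[Si](C)(C)Cl
Why: Me3SiCl-accelerated 1,4-addition of a Gilman cuprate with regiospecific trapping of the enolate as the silyl enol ether; the methyl group should enter anti to the C4 methyl, but this centre is made trigonal again in step 4.

Step 4
Reactants: 4 trimethyl{[(3R,4S)-3,4-dimethylcyclohex-1-en-1-yl]oxy}silane
Product: 5 (4S)-3,4-dimethylcyclohex-2-en-1-one
Conditions: Pd(OAc)2 (10 mol %), O2 (1 atm), DMSO, 25 °C
Reagents that add atoms: none
Why: Second Saegusa–Ito oxidation; β-hydride elimination can only take the C3 hydrogen, so the β-methyl enone forms with the C4 stereocentre untouched.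

Step 5
Reactants: 6 1,2,4,5-tetramethoxybenzene
Product: 8 (2,3,5,6-tetramethoxyphenyl)methanol, via (2,3,5,6-tetramethoxyphenyl)lithium 7 (not isolated)
Conditions: n-BuLi, THF, 0 °C; (CH2O)n, −78→25 °C; H2O
Reagents that add atoms: formaldehyde (as paraformaldehyde), C=O
Why: Directed ortho-lithiation between two methoxy groups (the two free positions are equivalent, so there is no regiochemical issue), followed by addition of the aryllithium to formaldehyde.

Step 6
Reactants: 8 (2,3,5,6-tetramethoxyphenyl)methanol
Product: 9 3-(chloromethyl)-1,2,4,5-tetramethoxybenzene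
Conditions: SOCl2, CH2Cl2, 0 °C
Reagents that add atoms: thionyl chloride, O=S(Cl)Cl
Why: Chlorodehydroxylation of an activated benzylic alcohol through its chlorosulfite; the chloride is preferred to the bromide because it is less prone to Wurtz coupling in step 7.

Step 7
Reactants: 9 3-(chloromethyl)-1,2,4,5-tetramethoxybenzene; 5 (4S)-3,4-dimethylcyclohex-2-en-1-one
Product: 11 trimethyl({(3R,4S)-3,4-dimethyl-3-[(2,3,5,6-tetramethoxyphenyl)methyl]cyclohex-1-en-1-yl}oxy)silane, via benzylic Grignard reagent 10 (not isolated)
Conditions: Mg, THF, 0 °C (slow addition of 9); then CuBr·SMe2 (10 mol %), HMPA, Me3SiCl, 5, THF, −78 °C; Et3N, NaHCO3(aq)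
Reagents that add atoms: chlorotrimethylsilane, C[Si](C)(C)Cl
Why: Copper-catalysed conjugate addition of a Grignard reagent activated by Me3SiCl/HMPA, with in situ silylation of the enolate. The C4 methyl of 5 sits pseudoaxial to avoid allylic strain with the C3 methyl and the nucleophile adds axially on the opposite face, so C11 ends trans to the C8 methyl and C9 is set. The enol ether double bond lies between C5 and C10 because that is where the conjugate addition leaves it.

Step 8
Reactants: 11 trimethyl({(3R,4S)-3,4-dimethyl-3-[(2,3,5,6-tetramethoxyphenyl)methyl]cyclohex-1-en-1-yl}oxy)silane; 12 3-(trimethylsilyl)but-3-en-2-one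
Product: 15 (4aR,5R,6S)-5,6-dimethyl-5-[(2,3,5,6-tetramethoxyphenyl)methyl]-4,4a,5,6,7,8-hexahydronaphthalen-2(3H)-one, via lithium enolate 13 (not isolated), via silyl diketone 14 (not isolated)
Conditions: MeLi, THF, 0→25 °C; 12, −78→−20 °C; then KOH, MeOH/H2O, 65 °C
Reagents that add atoms: 3-(trimethylsilyl)but-3-en-2-one (12), CC(=O)C(=C)[Si](C)(C)C
Why: MeLi attacks silicon and releases lithium enolate 13; its C5–C10 regiochemistry is inherited from step 7 and is not intrinsic, since the C5 ketone has hydrogens at both C6 and C10, so proton sources are excluded until the C–C bond is made. Enolate 13 adds through C10 to the CH2 terminus of 12 (C1–C10 bond), and the α-silyl group stabilises the adduct enolate 14, which suppresses polymerisation and proton transfer; the closest known reaction type is the Robinson annulation of a regiospecifically generated enolate with an α-silyl vinyl ketone. Methanolic KOH then cleaves the C–Si bond, the methyl ketone enolate attacks the C5 carbonyl in a 6-(enolendo)-exo-trig aldol closure (C4–C5 bond, ring A) and water is lost by E1cB elimination. C10 is the only new stereocentre and is controlled thermodynamically: it is α to the C5 carbonyl before closure and γ to the C3 carbonyl afterwards, so base can epimerise it through the enolate and the extended dienolate. Because C5 is trigonal and held in the enone plane, C1 must be equatorial on ring B, so each C10 epimer has only one ring B chair. The wanted epimer has H10 and the C9 methyl axial with C11 and the C8 methyl equatorial, whereas the other epimer must place both C11 and the C8 methyl axial and is expected to be the less stable. The kinetic Michael addition (axial, anti to the axial C9 methyl) would favour the wrong epimer, so the prolonged base treatment is essential. The step thus needs attack at C10 and not C6, secured by the regiodefined enolate and the silylated acceptor, and H10 cis to C11, secured by equilibration.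

Step 9
Reactants: 15 (4aR,5R,6S)-5,6-dimethyl-5-[(2,3,5,6-tetramethoxyphenyl)methyl]-4,4a,5,6,7,8-hexahydronaphthalen-2(3H)-one
Product: 16 (4aS,5R,6S)-1,1,5,6-tetramethyl-5-[(2,3,5,6-tetramethoxyphenyl)methyl]-3,4,4a,5,6,7-hexahydronaphthalen-2(1H)-one
Conditions: KOtBu, tBuOH/THF, 25 °C; MeI, 25→40 °C
Reagents that add atoms: iodomethane, CI
Why: Deconjugative α,α-dimethylation of a 4-en-3-one: KOtBu forms the heteroannular extended dienolate by removing a C6 hydrogen, and this is methylated at C4 twice (the second time after re-enolisation of the 4-methyl enone), leaving C4 quaternary and the alkene at C5=C6. No stereocentre is created, and C10 can no longer epimerise once C4 is quaternary (the change of its descriptor from R to S reflects ligand priorities only).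

Step 10
Reactants: 16 (4aS,5R,6S)-1,1,5,6-tetramethyl-5-[(2,3,5,6-tetramethoxyphenyl)methyl]-3,4,4a,5,6,7-hexahydronaphthalen-2(1H)-one
Product: 18 1,2,4,5-tetramethoxy-3-{[(1R,2S,8aS)-1,2,5,5-tetramethyl-1,2,3,5,6,7,8,8a-octahydronaphthalen-1-yl]methyl}benzene, via hydrazone 17 (not isolated)
Conditions: N2H4·H2O, n-BuOH, 120 °C; concentrate; KOtBu, DMSO, 25→70 °C
Reagents that add atoms: none
Why: Wolff–Kishner reduction in its two-stage form: the hydrazone anion tautomerises to the diazene, which loses N2. The alkene cannot move into conjugation because C4 is quaternary, and the low-temperature KOtBu/DMSO stage avoids hot hydroxide, which could demethylate the flanked aryl ethers.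

Step 11
Reactants: 18 1,2,4,5-tetramethoxy-3-{[(1R,2S,8aS)-1,2,5,5-tetramethyl-1,2,3,5,6,7,8,8a-octahydronaphthalen-1-yl]methyl}benzene
Product: 19 2,5-dimethoxy-3-{[(1R,2S,8aS)-1,2,5,5-tetramethyl-1,2,3,5,6,7,8,8a-octahydronaphthalen-1-yl]methyl}cyclohexa-2,5-diene-1,4-dione
Conditions: (NH4)2Ce(NO3)6, MeCN/H2O, 0 °C
Reagents that add atoms: water, O
Why: Oxidative demethylation of a para-dimethoxy pair by tetravalent cerium (two one-electron oxidations, each followed by ipso capture of water and loss of methanol). Either para pair gives the same 2,5-dimethoxy-3-alkylquinone by symmetry, and the hindered alkene is far harder to oxidise than the tetra-oxygenated arene.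

Step 12
Reactants: 19 2,5-dimethoxy-3-{[(1R,2S,8aS)-1,2,5,5-tetramethyl-1,2,3,5,6,7,8,8a-octahydronaphthalen-1-yl]methyl}cyclohexa-2,5-diene-1,4-dione
Product: 20 2-hydroxy-5-methoxy-3-{[(1R,2S,8aS)-1,2,5,5-tetramethyl-1,2,3,5,6,7,8,8a-octahydronaphthalen-1-yl]methyl}cyclohexa-2,5-diene-1,4-dione
Conditions: KOH, MeOH/H2O, 25 °C; then HCl(aq)
Reagents that add atoms: potassium hydroxide (hydroxide oxygen), [K+].[OH-]
Why: Addition–elimination of hydroxide at a vinylogous ester. The C2 methoxy group next to the alkyl substituent is twisted out of conjugation, so its carbon should be the more electrophilic, and the hydroxyquinone anion formed resists a second exchange.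

Step 13
Reactants: 20 2-hydroxy-5-methoxy-3-{[(1R,2S,8aS)-1,2,5,5-tetramethyl-1,2,3,5,6,7,8,8a-octahydronaphthalen-1-yl]methyl}cyclohexa-2,5-diene-1,4-dione; 21 3-methylbutan-1-amine
Product: 22 2-hydroxy-5-[(3-methylbutyl)amino]-3-{[(1R,2S,8aS)-1,2,5,5-tetramethyl-1,2,3,5,6,7,8,8a-octahydronaphthalen-1-yl]methyl}cyclohexa-2,5-diene-1,4-dione (nakijiquinone M)
Conditions: 21 (excess), EtOH, 25 °C; dilute acid wash
Reagents that add atoms: 3-methylbutan-1-amine (21), CC(C)CCN
Why: Vinylogous transamidation: the primary amine adds to C5 and methanol is expelled, giving the vinylogous amide. The ionised C2 hydroxyl is not a leaving group, so the amine enters at C5 only.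

## Compound list

1 | 4-methylcyclohexan-1-one | CC1CCC(=O)CC1 | starting material
2 | trimethyl{[(4S)-4-methylcyclohex-1-en-1-yl]oxy}silane | C[C@@H]1CC=C(O[Si](C)(C)C)CC1 | intermediate
3 | (4S)-4-methylcyclohex-2-en-1-one | C[C@@H]1C=CC(=O)CC1 | intermediate
4 | trimethyl{[(3R,4S)-3,4-dimethylcyclohex-1-en-1-yl]oxy}silane (trans) | C[C@@H]1[C@@H](C)C=C(O[Si](C)(C)C)CC1 | intermediate
5 | (4S)-3,4-dimethylcyclohex-2-en-1-one | CC1=CC(=O)CC[C@@H]1C | intermediate
6 | 1,2,4,5-tetramethoxybenzene | COc1cc(OC)c(OC)cc1OC | starting material
7 | (2,3,5,6-tetramethoxyphenyl)lithium | COc1cc(OC)c(OC)c([Li])c1OC | intermediate (not isolated)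
8 | (2,3,5,6-tetramethoxyphenyl)methanol | COc1cc(OC)c(OC)c(CO)c1OC | intermediate
9 | 3-(chloromethyl)-1,2,4,5-tetramethoxybenzene | COc1cc(OC)c(OC)c(CCl)c1OC | intermediate
10 | [(2,3,5,6-tetramethoxyphenyl)methyl]magnesium chloride | COc1cc(OC)c(OC)c(C[Mg]Cl)c1OC | intermediate (not isolated)
11 | trimethyl({(3R,4S)-3,4-dimethyl-3-[(2,3,5,6-tetramethoxyphenyl)methyl]cyclohex-1-en-1-yl}oxy)silane | COc1cc(OC)c(OC)c(C[C@@]2(C)C=C(O[Si](C)(C)C)CC[C@@H]2C)c1OC | intermediate
12 | 3-(trimethylsilyl)but-3-en-2-one | CC(=O)C(=C)[Si](C)(C)C | starting material
13 | lithium (3R,4S)-3,4-dimethyl-3-[(2,3,5,6-tetramethoxyphenyl)methyl]cyclohex-1-en-1-olate | COc1cc(OC)c(OC)c(C[C@@]2(C)C=C(O[Li])CC[C@@H]2C)c1OC | intermediate (not isolated)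
14 | (3R,4S)-3,4-dimethyl-2-[3-oxo-2-(trimethylsilyl)butyl]-3-[(2,3,5,6-tetramethoxyphenyl)methyl]cyclohexan-1-one (ring C2 and the silyl-bearing carbon are epimer mixtures) | COc1cc(OC)c(OC)c(C[C@@]2(C)C(CC(C(C)=O)[Si](C)(C)C)C(=O)CC[C@@H]2C)c1OC | intermediate (not isolated)
15 | (4aR,5R,6S)-5,6-dimethyl-5-[(2,3,5,6-tetramethoxyphenyl)methyl]-4,4a,5,6,7,8-hexahydronaphthalen-2(3H)-one | COc1cc(OC)c(OC)c(C[C@@]2(C)[C@@H]3CCC(=O)C=C3CC[C@@H]2C)c1OC | intermediate
16 | (4aS,5R,6S)-1,1,5,6-tetramethyl-5-[(2,3,5,6-tetramethoxyphenyl)methyl]-3,4,4a,5,6,7-hexahydronaphthalen-2(1H)-one | COc1cc(OC)c(OC)c(C[C@@]2(C)[C@@H]3CCC(=O)C(C)(C)C3=CC[C@@H]2C)c1OC | intermediate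
17 | hydrazone of 16 at the ring carbonyl | COc1cc(OC)c(OC)c(C[C@@]2(C)[C@@H]3CCC(=NN)C(C)(C)C3=CC[C@@H]2C)c1OC | intermediate (not isolated)
18 | 1,2,4,5-tetramethoxy-3-{[(1R,2S,8aS)-1,2,5,5-tetramethyl-1,2,3,5,6,7,8,8a-octahydronaphthalen-1-yl]methyl}benzene | COc1cc(OC)c(OC)c(C[C@@]2(C)[C@@H]3CCCC(C)(C)C3=CC[C@@H]2C)c1OC | intermediate
19 | 2,5-dimethoxy-3-{[(1R,2S,8aS)-1,2,5,5-tetramethyl-1,2,3,5,6,7,8,8a-octahydronaphthalen-1-yl]methyl}cyclohexa-2,5-diene-1,4-dione | COC1=CC(=O)C(OC)=C(C[C@@]2(C)[C@@H]3CCCC(C)(C)C3=CC[C@@H]2C)C1=O | intermediate
20 | 2-hydroxy-5-methoxy-3-{[(1R,2S,8aS)-1,2,5,5-tetramethyl-1,2,3,5,6,7,8,8a-octahydronaphthalen-1-yl]methyl}cyclohexa-2,5-diene-1,4-dione | COC1=CC(=O)C(O)=C(C[C@@]2(C)[C@@H]3CCCC(C)(C)C3=CC[C@@H]2C)C1=O | intermediate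
21 | 3-methylbutan-1-amine (isopentylamine) | CC(C)CCN | starting material
22 | 2-hydroxy-5-[(3-methylbutyl)amino]-3-{[(1R,2S,8aS)-1,2,5,5-tetramethyl-1,2,3,5,6,7,8,8a-octahydronaphthalen-1-yl]methyl}cyclohexa-2,5-diene-1,4-dione (nakijiquinone M) | CC(C)CCNC1=CC(=O)C(O)=C(C[C@@]2(C)[C@@H]3CCCC(C)(C)C3=CC[C@@H]2C)C1=O | target

## Step count and least certain steps

Total: 13 steps. Longest linear sequence: 11 steps (from 1 through steps 1–4 and 7–13); the arene branch (steps 5 and 6) joins at step 7.

**Step 8 (key step).** Bond formation at C10, a neopentyl-type enolate carbon, may be slow. Proton transfer between enolates (loss of the enolate regiochemistry and annulation at C6) or anionic polymerisation of the acceptor could then compete. The base-mediated epimerisation at C10 may also stop short of equilibrium, or the equilibrium may be less one-sided than the conformational argument suggests. Fallback, from 11 back to 15: a Mukaiyama–Michael addition of 11 to but-3-en-2-one (BF3·OEt2, iPrOH, CH2Cl2, −78 °C) forms the C1–C10 bond without any free enolate and should give (2S,3R,4S)-3,4-dimethyl-2-(3-oxobutyl)-3-[(2,3,5,6-tetramethoxyphenyl)methyl]cyclohexan-1-one F1 (both C10 epimers are expected; the one named is the one wanted). C10 is then equilibrated at this stage, where it is simply α to a ketone (NaOMe, MeOH, 25 °C), with separation and recycling of the unwanted epimer if needed. Ring A is closed with KOH/MeOH at 65 °C, which rejoins the route at 15.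

**Step 7.** Wurtz homocoupling during formation of the electron-rich benzylic Grignard reagent, direct 1,2-addition to the carbonyl, and slow transfer of a benzylic ligand from copper to a β,β-disubstituted enone are the likely failures. Fallback, from 9 back to 11: displacement of chloride with Bu3SnLi (THF, −78 °C) gives tributyl[(2,3,5,6-tetramethoxyphenyl)methyl]stannane F2. Tin–lithium exchange with n-BuLi (THF, −78 °C) gives [(2,3,5,6-tetramethoxyphenyl)methyl]lithium F3 without coupling products. CuBr·SMe2 (0.5 equiv) converts it into lithium bis[(2,3,5,6-tetramethoxyphenyl)methyl]cuprate F4, a stoichiometric homocuprate that is more nucleophilic than the catalytic magnesium system. Addition of 5 and Me3SiCl at −78 °C then gives 11.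

**Step 9.** Incomplete or excessive alkylation (mono-methyl enone, methylation at C2, O-methylation) is the main risk. Because C10 carries a hydrogen, competing formation of the alternative dienolate towards C10 is also possible, which would move the alkene to C5=C10. Fallback, from 11 back to 16: the first C4 methyl is brought in with the annulation partner. Mukaiyama–Michael addition of 11 to pent-1-en-3-one (BF3·OEt2, iPrOH, CH2Cl2, −78 °C) gives (2S,3R,4S)-3,4-dimethyl-2-(3-oxopentyl)-3-[(2,3,5,6-tetramethoxyphenyl)methyl]cyclohexan-1-one F5. KOH/MeOH at 65 °C closes it to (4aS,5R,6S)-1,5,6-trimethyl-5-[(2,3,5,6-tetramethoxyphenyl)methyl]-4,4a,5,6,7,8-hexahydronaphthalen-2(3H)-one F6. A single deconjugative methylation (KOtBu, tBuOH, MeI) then gives 16.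

**Step 10.** Hydrazone formation at a carbonyl flanked by a quaternary carbon may be slow, with azine formation in competition. If harsher basic conditions become necessary, nucleophilic demethylation of the flanked aryl methyl ethers threatens. Fallback, from 16 back to 18: thioketalisation (ethane-1,2-dithiol, BF3·OEt2, CH2Cl2, 0→25 °C) gives the 1,3-dithiolane of 16 at the ring carbonyl carbon F7, and desulfurisation with acetone-deactivated Raney Ni (EtOH, 78 °C; Mozingo reduction) gives 18 without strong base.

**Step 12.** Loss of regiocontrol in the methoxy exchange (hydroxide entering at C5 instead of C2) or double exchange would lead to the isomeric aminoquinone series after step 13. Any ortho-quinone regioisomer from step 11 would need to converge under the same conditions. Fallback, from 19 back to 22: both methoxy groups are hydrolysed (NaOH, H2O/MeOH, 65 °C; then acid) to 2,5-dihydroxy-3-{[(1R,2S,8aS)-1,2,5,5-tetramethyl-1,2,3,5,6,7,8,8a-octahydronaphthalen-1-yl]methyl}cyclohexa-2,5-diene-1,4-dione F8. Condensation with 21 (EtOH, AcOH cat., 25–50 °C) is expected at C5, the hydroxyl carbon not shielded by the neopentyl substituent, as in the known amination of 2,5-dihydroxy-3-alkylquinones, and gives 22 directly.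

**Step 1.** Incomplete discrimination of the enantiotopic α-hydrogens would leave the whole sequence short of enantiopurity, since no later step corrects it. Fallback, from 5 back to 5: addition of lithiated (S)-N,S-dimethyl-S-phenylsulfoximine (THF, −78 °C) to the carbonyl of insufficiently enriched 5 gives diastereomeric β-hydroxysulfoximines. The adduct of the (S)-enone, (4S)-3,4-dimethyl-1-{[(S)-N-methyl-S-phenylsulfonimidoyl]methyl}cyclohex-2-en-1-ol F9 (carbinol configuration unassigned), is separated by chromatography. Thermolysis (toluene, 110 °C) reverses the addition and returns enantiopure 5.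

## Further compounds

F1 | step 8 | (2S,3R,4S)-3,4-dimethyl-2-(3-oxobutyl)-3-[(2,3,5,6-tetramethoxyphenyl)methyl]cyclohexan-1-one | COc1cc(OC)c(OC)c(C[C@@]2(C)[C@H](CCC(C)=O)C(=O)CC[C@@H]2C)c1OC
F2 | step 7 | tributyl[(2,3,5,6-tetramethoxyphenyl)methyl]stannane | CCCC[Sn](CCCC)(CCCC)Cc1c(OC)c(OC)cc(OC)c1OC
F3 | step 7 | [(2,3,5,6-tetramethoxyphenyl)methyl]lithium | COc1cc(OC)c(OC)c(C[Li])c1OC
F4 | step 7 | lithium bis[(2,3,5,6-tetramethoxyphenyl)methyl]cuprate | [Li+].COc1cc(OC)c(OC)c(C[Cu-]Cc2c(OC)c(OC)cc(OC)c2OC)c1OC
F5 | step 9 | (2S,3R,4S)-3,4-dimethyl-2-(3-oxopentyl)-3-[(2,3,5,6-tetramethoxyphenyl)methyl]cyclohexan-1-one | COc1cc(OC)c(OC)c(C[C@@]2(C)[C@H](CCC(=O)CC)C(=O)CC[C@@H]2C)c1OC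
F6 | step 9 | (4aS,5R,6S)-1,5,6-trimethyl-5-[(2,3,5,6-tetramethoxyphenyl)methyl]-4,4a,5,6,7,8-hexahydronaphthalen-2(3H)-one | COc1cc(OC)c(OC)c(C[C@@]2(C)[C@@H]3CCC(=O)C(C)=C3CC[C@@H]2C)c1OC
F7 | step 10 | 1,3-dithiolane (ethylene dithioketal) of 16 at the ring carbonyl carbon | COc1cc(OC)c(OC)c(C[C@@]2(C)[C@@H]3CCC4(SCCS4)C(C)(C)C3=CC[C@@H]2C)c1OC
F8 | step 12 | 2,5-dihydroxy-3-{[(1R,2S,8aS)-1,2,5,5-tetramethyl-1,2,3,5,6,7,8,8a-octahydronaphthalen-1-yl]methyl}cyclohexa-2,5-diene-1,4-dione | O=C1C=C(O)C(=O)C(C[C@@]2(C)[C@@H]3CCCC(C)(C)C3=CC[C@@H]2C)=C1O
F9 | step 1 | (4S)-3,4-dimethyl-1-{[(S)-N-methyl-S-phenylsulfonimidoyl]methyl}cyclohex-2-en-1-ol | C[C@H]1CCC(O)(C[S@@](=O)(=NC)c2ccccc2)C=C1C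
A1 | alternative 1 | 1,2,4,5-tetramethoxy-3-[(2E,6E)-3,7,11-trimethyldodeca-2,6,10-trien-1-yl]benzene | COc1cc(OC)c(OC)c(C/C=C(\C)CC/C=C(\C)CCC=C(C)C)c1OC
A2 | alternative 1 | drim-7-en-11-yl-2,3,5,6-tetramethoxybenzene (trans-fused, 9β-arylmethyl) | C[C@]12CCCC(C)(C)[C@@H]1CC=C(C)[C@@H]2Cc3c(OC)c(OC)cc(OC)c3OC
A3 | alternative 2 | (4S,6R)-6-(6,6-dimethylcyclohex-1-en-1-yl)-4-methyl-3-[(2,3,5,6-tetramethoxyphenyl)methyl]oxan-2-one | O=C1O[C@@H](C2=CCCCC2(C)C)C[C@H](C)C1Cc1c(OC)c(OC)cc(OC)c1OC
A4 | alternative 2 | decalin C9 carboxylic acid (carboxyl carbon is the future C9 methyl) | COc1cc(OC)c(OC)c(C[C@@]2(C(=O)O)[C@@H]3CCCC(C)(C)C3=CC[C@@H]2C)c1OC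
A5 | alternative 3 | 6,6-dimethyl-1-vinylcyclohex-1-ene | C=CC1=CCCCC1(C)C
A6 | alternative 3 | (E)-2-methylbut-2-enal | C/C=C(\C)C=O
A7 | alternative 3 | decalin C11 aldehyde with C8, C9 and C10 set | O=C[C@@]1(C)[C@@H]2CCCC(C)(C)C2=CC[C@@H]1C
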